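## Analysis of the target

Conventions used throughout: the ring carbons are C1 (OMe), C2=C3 (C3 carries C7H2OBz), C4 (OH), C5 (OBz) and C6 (OH). With the ring drawn flat and C1→C6 running counterclockwise, β means toward the viewer and α away from it. Compound numbers are those of the steps and of the compound list.

- Target 13 is a single cyclohexene, [(3R,4R,5R,6R)-5-(benzoyloxy)-4,6-dihydroxy-3-methoxycyclohex-1-en-1-yl]methyl benzoate. It has no quaternary carbon and no carbon branch other than C7.
- The four stereocentres are 1β-OMe, 6β-OH, 5α-OBz and 4α-OH, all R in the numbering used here. C1/C6 are cis, C6/C5 trans and C5/C4 cis; C1 and C4 sit trans across the alkene.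
- The C5 benzoate lies between two free hydroxyls (C4 cis, C6 trans), so any basic late step invites acyl migration.
- C1–OMe, C4–OH and C7–OBz are all allylic, and the ring is only two eliminations away from a benzoate arene.
- The difficulty is not the carbon skeleton. Five oxygens on contiguous carbons must end in three different states (ether, free hydroxyl, benzoate), and four oxygenated stereocentres must be set relative to each other and absolutely.
- The strategy rests on two features. C7 on C3 and the oxygen on C6 are 1,4 to each other and can be the two ends of a C7(=O)–O lactone bridge. C4 and C5, the carbons between them, carry cis oxygens that can come from one Z-dioxygenated alkene.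
- Both features are present in the bridged lactone 3, made from 1 and 2. In 3 the oxygens are stored in different functional groups: C6–O in the lactone, C4–O/C5–O in the carbonate, and C1–O is introduced later as an epoxide. This is what makes their differentiation possible.

## Retrosynthetic reasoning

**13 ⇐ 12.** The last bond formed is the O–H of C6, by removing a silyl ether. C6–OH must be masked while C5 and C7 are acylated, and a silyl ether can be removed by fluoride under slightly acidic conditions, where the C5 benzoate does not migrate.

**12 ⇐ 10.** The two acyl–oxygen bonds at C7 and C5 are cut together, giving triol 10. This relies on the intrinsic reactivity order: primary allylic C7–OH first, equatorial C5–OH second, pseudoaxial C4–OH (flanked by the substituted alkene carbon C3) last. The forward reaction has to acylate twice and stop.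

**10 ⇐ 8.** C7–OH and the C4/C5 diol are traced back to an ester and a cyclic carbonate, both cleaved by one hydride reduction. The carbonate therefore serves as the C4/C5 protecting group from the first step to this point and needs no step of its own for removal.

**8 ⇐ 7.** The O–CH3 bond at C1 is cut. In 7 the C1 hydroxyl is the only free one, so the methyl ether can be placed without any selectivity question.

**7 ⇐ 6.** The C2=C3 alkene together with the C1 hydroxyl is the retron of a β,γ-epoxy ester. Removing the C3 proton opens the C2–O bond and leaves C1–O untouched. This places the alkene correctly and sets C1–O β, cis to C6–O.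

**6 ⇐ 5 ⇐ 4.** The silyl group on C6 is removed and the epoxide is traced back to the C1=C2 alkene of 4. The free C6 hydroxyl of 4 directs the oxidant to the β face, which the α-carbonate also leaves open. C6–O is capped before C1–O exists, and this timing tells the two cis hydroxyls apart.

**4 ⇐ 3.** The hydroxy ester is the opened form of the bridged lactone. The opening is planned under acid. An alkoxide in alcohol, applied to the epoxidised adduct, would open the lactone and the epoxide in one operation but would also transesterify the carbonate, releasing C1, C4, C5 and C6 hydroxyls together with no means of telling them apart. Opening the three oxygen-storing groups in the order lactone, epoxide, carbonate avoids this.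

**3 ⇐ 1 + 2.** The C3–C4 and C5–C6 bonds are cut in a [4+2] sense. Nowhere else can the ring be cut so that both fragments are purchased, and this cut creates all four stereocentres of the adduct in one event. The forward reaction must be endo-selective and face-selective and must keep CO2 in place.

## Alternatives that were turned down

**Alternative 1:** The ring is cut at C1–C2 and C3–C4.
- Forward step: a titanium–alkyne complex, made from the silyl alkyne A3 with Ti(OiPr)4 and iPrMgCl (formally divalent titanium), adds through both alkyne carbons to the two formyl groups of the acetonide dialdehyde A2, giving the cyclohexenediol A1.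
- For it: the trans C5/C6 diol and the absolute configuration come from the chiral pool, C7 arrives at its final oxidation level, and the ring is made from two small pieces in one step. On absolute configuration and convergence it is stronger than the chosen route.
- Against it:
  - C1 and C4 are new stereocentres formed in two carbonyl additions of different kind (one intermolecular, one ring-closing). Nothing in A2 clearly enforces the required pattern, each new hydroxyl cis to its acetonide neighbour.
  - The ring-closing insertion must use the titanium–carbon bond next to silicon, the less reactive one.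
  - A2 is a hydrate-forming, epimerisable dialdehyde that can also react with two titanium complexes instead of one.
  - Afterwards C5 and C6 sit in one acetonide and must still be told apart, C1 must be methylated in the presence of C4–OH, and the vinylsilane must be removed without allylic shift.
- Comparison: the chosen route obtains the relative configuration from a concerted cycloaddition and a directed epoxidation, and keeps each oxygen in a separate functional group.

**Alternative 2:** The ring is cut at C1–C2 and traced to a sugar.
- Forward step: Ti(OiPr)Cl3 cleaves the ring C–O bond at the anomeric carbon of the hex-5-enopyranoside A5. The resulting titanium enolate carbon attacks the methoxy-stabilised cation, giving cyclohexanone A4.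
- For it: it is stronger than the chosen route on two points. The anomeric methoxy group survives and becomes C1–OMe directly, and the hydroxyl pattern (benzoate on C5 between two benzyl ethers) is fixed by standard carbohydrate protecting-group chemistry with secure absolute configuration.
- Against it:
  - A4 has neither C7 nor the alkene. Homologation at the ketone carbon C3 requires enolisation of a ketone that is β-methoxy on one side and α-benzyloxy/β-benzoyloxy on the other, so E1cB loss of methoxide or benzoate and epimerisation at C4 are likely.
  - A5 has the altro pattern, which needs a multistep epoxide detour from a common hexose. If the anomeric configuration is retained, as is usual for this rearrangement, the less accessible 1,2-cis anomer is needed.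
  - The two benzyl ethers must finally be removed in the presence of an alkene, an allylic ether and two benzoates, which excludes hydrogenolysis.
- Comparison: the chosen route buys its precursor, carries C7 from the start as the lactone carbonyl on C3, and places the alkene by the epoxide opening.

**Alternative 3:** The ring is cut at C1–C6.
- Forward step: CrCl2 (divalent chromium) and Me3SiI convert the dimethyl acetal of the acyclic aldehyde A7 into a γ-methoxyallylchromium species. This adds through C1 to the C6 aldehyde with allylic transposition, giving A6.
- For it: the end-game is clearly better than in the chosen route. A6 already has C1–OMe (from the acetal), free C6–OH, the C5 benzoate and the C2=C3 alkene; only two desilylations and one primary benzoylation remain.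
- Against it:
  - A7 is costly to make: a stereodefined Z-trisubstituted alkene, two stereocentres, three different protecting groups and an α-benzoyloxy aldehyde that can epimerise at C5 or eliminate the C4 silyloxy group.
  - Me3SiI threatens the silyl ethers and the aldehyde.
  - Chromium must sit on the fully substituted C3 and deliver C1 through a bridged transition state in which the metal-bearing carbon is part of the forming ring. The chair model that predicts acyclic additions does not transfer, so the C1/C6 cis relationship is not assured.
- Comparison: the chosen route has a longer end-game but needs no synthesis of its precursor and sets the relative configuration in a concerted step.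

Key step: step 1

Assumption: the facial sense induced by the catalyst cannot be derived with certainty for this diene. The two catalyst enantiomers are equally available; the one leading to 3 is taken.

## Steps

Step 1
Reactants: 1 2H-pyran-2-one; 2 vinylene carbonate
Product: 3 endo adduct 3,5,8-trioxatricyclo[5.2.2.0(2,6)]undec-10-ene-4,9-dione (lactone C7(=O)–O bridging C3 and C6 on the β face; cyclic carbonate on C4/C5 on the α face; alkene C1=C2)
Conditions: 2 (3 equiv), oxazaborolidinium salt from 3,3-diphenyl-1-(2-methylphenyl)tetrahydro-1H,3H-pyrrolo[1,2-c][1,3,2]oxazaborole (C24H24BNO, 20 mol %, whichever enantiomer leads to 3) and (CF3SO2)2NH (18 mol %), CH2Cl2, 12 kbar, 20 °C; then Et3N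
Reagents that add atoms: none
Why: Proposed new method: the boron Lewis acid binds the lactone carbonyl of 1 (lone pair on the C3 side, with a C3–H···O contact to the catalyst) and lowers the LUMO of the pyrone diene, so that it combines with the oxygen-substituted alkene 2 in a concerted, asynchronous, inverse-demand [4+2] cycloaddition across pyrone C3 and C6; pressure accelerates this addition (strongly negative activation volume) at a temperature at which the adduct does not extrude CO2. The closest known reaction types are the pressure- or Lewis-acid-promoted Diels–Alder additions of 2-pyrones that retain the lactone bridge and the oxazaborolidinium-catalysed enantioselective Diels–Alder reactions of unsaturated esters and lactones; new here is the pairing with this dienophile and the pyrone as the activated partner. The one ring closed, the carbocycle C1–C6, is closed by suprafacial–suprafacial cycloaddition forming C3–C4 and C5–C6, which turns the pyrone ring into the C7(=O)–O bridge of a 2-oxabicyclo[2.2.2]octenone. C4 and C5 are cis because the Z-alkene adds suprafacially, and they lie anti to the lactone bridge (endo) because the carbonate sits under the diene in the more compact transition state, which pressure and secondary overlap both favour. C3 and C6, and with them the absolute configuration of all four centres, are fixed by the pyrone face that the aryl groups of the catalyst leave open. No regiochemical question arises because 2 is symmetric; the selectivities needed are endo over exo and one diene face over the other.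

Step 2
Reactants: 3 endo adduct
Product: 4 methyl 6β-hydroxy-4α,5α-(carbonyldioxy)cyclohex-1-ene-3β-carboxylate
Conditions: TsOH·H2O (0.1 equiv), MeOH, 0 to 20 °C; Et3N before concentration
Reagents that add atoms: methanol, CO
Why: Acid-catalysed lactone methanolysis (transesterification): the boat-locked bridged δ-lactone is strained and opens in excess methanol, whereas a five-membered carbonate is far less prone to acid-catalysed alcoholysis and the β,γ-alkene does not migrate without base; no stereocentre is touched, and the opened ring can no longer lose CO2 by cycloreversion.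

Step 3
Reactants: 4 hydroxy ester
Product: 5 methyl 1β,2β-epoxy-6β-hydroxy-4α,5α-(carbonyldioxy)cyclohexane-3β-carboxylate
Conditions: mCPBA (1.5 equiv), CH2Cl2, 0 to 20 °C
Reagents that add atoms: 3-chloroperbenzoic acid, O=C(OO)c1cccc(Cl)c1
Why: Hydroxyl-directed (Henbest-type) peracid epoxidation: the allylic C6–OH hydrogen-bonds the peracid and delivers oxygen to the β face, the same face that the α-carbonate leaves open, so C1 and C2 are set with the epoxide cis to C6–OH.

Step 4
Reactants: 5 epoxy alcohol
Product: 6 methyl 1β,2β-epoxy-6β-(tert-butyldimethylsilyloxy)-4α,5α-(carbonyldioxy)cyclohexane-3β-carboxylate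
Conditions: t-BuMe2SiOTf (1.3 equiv), 2,6-lutidine (2 equiv), CH2Cl2, −78 °C
Reagents that add atoms: tert-butyldimethylsilyl triflate, CC(C)(C)[Si](C)(C)OS(=O)(=O)C(F)(F)F
Why: Silylation of the only hydroxyl with a silyl triflate and a hindered pyridine base that is too weak to enolise the ester; C6–O is capped before C1–O is released, which is what later distinguishes the two cis oxygens.

Step 5
Reactants: 6 silylated epoxy ester
Product: 7 methyl 1β-hydroxy-6β-(tert-butyldimethylsilyloxy)-4α,5α-(carbonyldioxy)cyclohex-2-ene-3-carboxylate
Conditions: DBU (1.1 equiv), CH2Cl2, −20 to 0 °C; AcOH quench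
Reagents that add atoms: none
Why: E1cB-type opening of a β,γ-epoxy ester: DBU removes the α-hydrogen at C3, which is anti-periplanar to the strained C2–O bond, giving the conjugated C2=C3 alkene and the C1 hydroxyl with retention at C1 because the C1–O bond is not broken; the C4–O carbonate bond is syn to the departing proton and unstrained, so it should not compete.

Step 6
Reactants: 7 γ-hydroxy enoate
Product: 8 methyl 1β-methoxy-6β-(tert-butyldimethylsilyloxy)-4α,5α-(carbonyldioxy)cyclohex-2-ene-3-carboxylate
Conditions: MeOTf (3 equiv), 2,6-di-tert-butyl-4-methylpyridine (4 equiv), CH2Cl2, 0 to 20 °C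
Reagents that add atoms: methyl triflate, COS(=O)(=O)C(F)(F)F
Why: O-Methylation of the single free hydroxyl with methyl triflate and a non-nucleophilic pyridine base; the medium stays non-basic, so the enoate, the carbonate and the silyl ether are untouched, silyl migration is avoided and no stereocentre is affected.

Step 7
Reactants: 8 methyl ether
Product: 10 3-(hydroxymethyl)-1β-methoxy-6β-(tert-butyldimethylsilyloxy)cyclohex-2-ene-4α,5α-diol, via carbonate-protected allylic alcohol 9 (not isolated)
Conditions: i-Bu2AlH (8 equiv), CH2Cl2, −78 to 0 °C; aq. KNaC4H4O6
Reagents that add atoms: none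
Why: Hydride reduction: i-Bu2AlH reduces the conjugated ester by 1,2-addition to the allylic alcohol at low temperature and, on warming with excess reagent, cleaves the cyclic carbonate reductively to the C4/C5 diol, so the carbonate needs no separate deprotection; the methyl ether, silyl ether and alkene are inert.

Step 8
Reactants: 10 triol
Product: 12 [5α-benzoyloxy-4α-hydroxy-1β-methoxy-6β-(tert-butyldimethylsilyloxy)cyclohex-2-en-3-yl]methyl benzoate, via C7 monobenzoate 11 (not isolated)
Conditions: BzCl (2.1 equiv), pyridine, CH2Cl2, −40 to −20 °C
Reagents that add atoms: benzoyl chloride, O=C(Cl)c1ccccc1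
Why: Regioselective acylation of a polyol: the primary allylic C7–OH reacts first, then the equatorial C5–OH; C4–OH is pseudoaxial (avoiding A(1,2) strain with the C3 substituent) and flanked by C3 carrying CH2OBz, the same situation as the axial 4-hydroxyl of galactopyranosides, which is acylated last, and the low temperature suppresses acyl migration.

Step 9
Reactants: 12 silyl ether dibenzoate
Product: 13 [(3R,4R,5R,6R)-5-(benzoyloxy)-4,6-dihydroxy-3-methoxycyclohex-1-en-1-yl]methyl benzoate (target)
Conditions: HF·pyridine, THF/pyridine, 0 to 20 °C
Reagents that add atoms: none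
Why: Fluoride-mediated desilylation in a slightly acidic buffered medium, which cleaves the secondary silyl ether without the base that would let the C5 benzoate migrate to C4 or C6; benzoates, the allylic ether and the alkene are stable to HF·pyridine.

## Compound list

1 | 2H-pyran-2-one | O=C1C=CC=CO1 | starting material
2 | vinylene carbonate (1,3-dioxol-2-one) | O=C1OC=CO1 | starting material
3 | endo adduct, 3,5,8-trioxatricyclo[5.2.2.0(2,6)]undec-10-ene-4,9-dione (lactone bridge β, carbonate α) | O=C1O[C@@H]2C=C[C@H]1[C@H]3OC(=O)O[C@@H]23 | intermediate
4 | methyl 6β-hydroxy-4α,5α-(carbonyldioxy)cyclohex-1-ene-3β-carboxylate | C1=C[C@H](C(=O)OC)[C@H]2OC(=O)O[C@H]2[C@@H]1O | intermediate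
5 | methyl 1β,2β-epoxy-6β-hydroxy-4α,5α-(carbonyldioxy)cyclohexane-3β-carboxylate | O3[C@@H]1[C@H]3[C@H](C(=O)OC)[C@H]2OC(=O)O[C@H]2[C@@H]1O | intermediate
6 | methyl 1β,2β-epoxy-6β-(tert-butyldimethylsilyloxy)-4α,5α-(carbonyldioxy)cyclohexane-3β-carboxylate | O3[C@@H]1[C@H]3[C@H](C(=O)OC)[C@H]2OC(=O)O[C@H]2[C@@H]1O[Si](C)(C)C(C)(C)C | intermediate
7 | methyl 1β-hydroxy-6β-(tert-butyldimethylsilyloxy)-4α,5α-(carbonyldioxy)cyclohex-2-ene-3-carboxylate | O[C@@H]1C=C(C(=O)OC)[C@H]2OC(=O)O[C@H]2[C@@H]1O[Si](C)(C)C(C)(C)C | intermediate
8 | methyl 1β-methoxy-6β-(tert-butyldimethylsilyloxy)-4α,5α-(carbonyldioxy)cyclohex-2-ene-3-carboxylate | CO[C@@H]1C=C(C(=O)OC)[C@H]2OC(=O)O[C@H]2[C@@H]1O[Si](C)(C)C(C)(C)C | intermediate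
9 | 3-(hydroxymethyl)-1β-methoxy-6β-(tert-butyldimethylsilyloxy)cyclohex-2-ene-4α,5α-diyl carbonate (not isolated) | CO[C@@H]1C=C(CO)[C@H]2OC(=O)O[C@H]2[C@@H]1O[Si](C)(C)C(C)(C)C | intermediate
10 | 3-(hydroxymethyl)-1β-methoxy-6β-(tert-butyldimethylsilyloxy)cyclohex-2-ene-4α,5α-diol | CO[C@@H]1C=C(CO)[C@@H](O)[C@@H](O)[C@@H]1O[Si](C)(C)C(C)(C)C | intermediate
11 | [4α,5α-dihydroxy-1β-methoxy-6β-(tert-butyldimethylsilyloxy)cyclohex-2-en-3-yl]methyl benzoate (not isolated) | CO[C@@H]1C=C(COC(=O)c2ccccc2)[C@@H](O)[C@@H](O)[C@@H]1O[Si](C)(C)C(C)(C)C | intermediate
12 | [5α-benzoyloxy-4α-hydroxy-1β-methoxy-6β-(tert-butyldimethylsilyloxy)cyclohex-2-en-3-yl]methyl benzoate | CO[C@@H]1C=C(COC(=O)c2ccccc2)[C@@H](O)[C@@H](OC(=O)c2ccccc2)[C@@H]1O[Si](C)(C)C(C)(C)C | intermediate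
13 | [(3R,4R,5R,6R)-5-(benzoyloxy)-4,6-dihydroxy-3-methoxycyclohex-1-en-1-yl]methyl benzoate | CO[C@@H]1C=C(COC(=O)c2ccccc2)[C@@H](O)[C@@H](OC(=O)c2ccccc2)[C@@H]1O | target

## Step count and least certain steps

Total: 9 steps from 1 and 2. Longest linear sequence: 9 steps.

**Step 1 (key step, proposed new method).**
- What may go wrong:
  - slow cycloaddition, because the pyrone is a reluctant diene and the dienophile is only weakly electron-rich;
  - poor facial discrimination, because the catalyst holds the pyrone through a single Lewis-basic site;
  - Lewis-acid-induced ionisation of the allylic lactone C–O bond followed by aromatisation;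
  - sequestration of the catalyst by the carbonyl groups of 2 and of the product.
- Fallback, from 1 and 2, returning at 3: the cycloaddition is run without the chiral catalyst at about 15 kbar, a pressure-promoted pyrone Diels–Alder reaction of the known kind. Endo selectivity still fixes the relative configuration, so this should give 3 together with its mirror image, the enantiomeric endo adduct F1. The two are separated by preparative chromatography on a chiral stationary phase (amylose tris(3,5-dimethylphenylcarbamate)), and 3 is carried on.

**Step 5.**
- What may go wrong:
  - β-elimination toward C4 with loss of the carbonate oxygen instead of epoxide opening, since a carbonate is a good leaving group;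
  - silyl migration from C6–O to the newly formed C1 alkoxide;
  - further elimination toward an arene on prolonged exposure to base.
- Fallback, from 6, returning at 10:
  - K2CO3 in MeOH at 0 °C cleaves the carbonate first. Only a hydroxyl then remains at C4, so the E1cB step can open nothing but the epoxide. This gives the silylated triol ester F2.
  - 2,2-Dimethoxypropane with PPTS ties the only cis-diol (C4/C5) into the acetonide F3, leaving C1–OH free.
  - MeOTf with 2,6-di-tert-butyl-4-methylpyridine gives the methyl ether F4.
  - i-Bu2AlH gives the allylic alcohol F5.
  - 80 % aqueous AcOH removes the acetonide to give 10.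

**Step 8.**
- What may go wrong:
  - insufficient discrimination between C5–OH and C4–OH, because the bulky silyl ether on C6 also hinders C5;
  - over-benzoylation;
  - benzoyl migration between the cis C4 and C5 oxygens.
- Fallback, from 10, returning at 12:
  - PhCH(OMe)2 with camphorsulfonic acid closes the six-membered acetal across C7–O and C4–O. This is the thermodynamic preference known from 4,6-O-benzylidene galactosides, where a cis-vicinal alternative also exists. It gives the 4,7-O-benzylidene acetal F6 with C5–OH as the only free hydroxyl.
  - BzCl, pyridine and DMAP give the C5 benzoate F7.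
  - 80 % aqueous AcOH at 40 °C hydrolyses the acetal to the C4/C7 diol F8.
  - BzCl (1.05 equiv) with 2,4,6-collidine at −40 °C acylates only the primary hydroxyl, giving 12.

**Step 2.**
- What may go wrong:
  - partial methanolysis of the carbonate under the acid;
  - relactonisation on concentration;
  - solvolysis at the allylic C6–O bond.
- Fallback, from 3, returning at 10: the carbonate is given up at once.
  - HCl in MeOH (from AcCl) at 20 °C methanolyses both the lactone and the carbonate to the triol ester F9.
  - 2,2-Dimethoxypropane with TsOH protects the cis C4/C5 diol as the acetonide F10, leaving C6–OH free (C5/C6 are trans).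
  - mCPBA, directed by C6–OH, gives the epoxy alcohol F11.
  - t-BuMe2SiOTf with 2,6-lutidine gives the silyl ether F12.
  - DBU opens the epoxide, now with no competing leaving group at C4, to give F3, which continues through F4 and F5 to 10 as described for step 5.

## Further compounds

F1 | step 1 | enantiomer of endo adduct 3 | O=C1O[C@H]2C=C[C@@H]1[C@@H]3OC(=O)O[C@H]23
F2 | step 5 | methyl 1β,4α,5α-trihydroxy-6β-(tert-butyldimethylsilyloxy)cyclohex-2-ene-3-carboxylate | O[C@@H]1C=C(C(=O)OC)[C@@H](O)[C@@H](O)[C@@H]1O[Si](C)(C)C(C)(C)C
F3 | step 5 | methyl 1β-hydroxy-4α,5α-(isopropylidenedioxy)-6β-(tert-butyldimethylsilyloxy)cyclohex-2-ene-3-carboxylate | O[C@@H]1C=C(C(=O)OC)[C@H]2OC(C)(C)O[C@H]2[C@@H]1O[Si](C)(C)C(C)(C)C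
F4 | step 5 | methyl 1β-methoxy-4α,5α-(isopropylidenedioxy)-6β-(tert-butyldimethylsilyloxy)cyclohex-2-ene-3-carboxylate | CO[C@@H]1C=C(C(=O)OC)[C@H]2OC(C)(C)O[C@H]2[C@@H]1O[Si](C)(C)C(C)(C)C
F5 | step 5 | [1β-methoxy-4α,5α-(isopropylidenedioxy)-6β-(tert-butyldimethylsilyloxy)cyclohex-2-en-3-yl]methanol | CO[C@@H]1C=C(CO)[C@H]2OC(C)(C)O[C@H]2[C@@H]1O[Si](C)(C)C(C)(C)C
F6 | step 8 | 4,7-O-benzylidene acetal of 10 (phenyl equatorial; C5–OH free) | CO[C@@H]1C=C2CO[C@@H](c3ccccc3)O[C@H]2[C@@H](O)[C@@H]1O[Si](C)(C)C(C)(C)C
F7 | step 8 | 5-O-benzoate of the 4,7-O-benzylidene acetal | CO[C@@H]1C=C2CO[C@@H](c3ccccc3)O[C@H]2[C@@H](OC(=O)c2ccccc2)[C@@H]1O[Si](C)(C)C(C)(C)C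
F8 | step 8 | 4α-hydroxy-3-(hydroxymethyl)-1β-methoxy-6β-(tert-butyldimethylsilyloxy)cyclohex-2-en-5α-yl benzoate | CO[C@@H]1C=C(CO)[C@@H](O)[C@@H](OC(=O)c2ccccc2)[C@@H]1O[Si](C)(C)C(C)(C)C
F9 | step 2 | methyl 4α,5α,6β-trihydroxycyclohex-1-ene-3β-carboxylate | C1=C[C@H](C(=O)OC)[C@@H](O)[C@@H](O)[C@@H]1O
F10 | step 2 | methyl 6β-hydroxy-4α,5α-(isopropylidenedioxy)cyclohex-1-ene-3β-carboxylate | C1=C[C@H](C(=O)OC)[C@H]2OC(C)(C)O[C@H]2[C@@H]1O
F11 | step 2 | methyl 1β,2β-epoxy-6β-hydroxy-4α,5α-(isopropylidenedioxy)cyclohexane-3β-carboxylate | O3[C@@H]1[C@H]3[C@H](C(=O)OC)[C@H]2OC(C)(C)O[C@H]2[C@@H]1O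
F12 | step 2 | methyl 1β,2β-epoxy-6β-(tert-butyldimethylsilyloxy)-4α,5α-(isopropylidenedioxy)cyclohexane-3β-carboxylate | O3[C@@H]1[C@H]3[C@H](C(=O)OC)[C@H]2OC(C)(C)O[C@H]2[C@@H]1O[Si](C)(C)C(C)(C)C
A1 | alternative 1 | cyclohexene-1,4-diol with C5/C6 acetonide, trimethylsilyl on C2 and tert-butyldimethylsilyl ether on C7 | O[C@@H]1C(=C(CO[Si](C)(C)C(C)(C)C)[C@@H](O)[C@H]2OC(C)(C)O[C@H]12)[Si](C)(C)C
A2 | alternative 1 | (4S,5S)-2,2-dimethyl-1,3-dioxolane-4,5-dicarbaldehyde | O=C[C@H]1OC(C)(C)O[C@@H]1C=O
A3 | alternative 1 | tert-butyldimethyl{[3-(trimethylsilyl)prop-2-yn-1-yl]oxy}silane | C[Si](C)(C)C#CCO[Si](C)(C)C(C)(C)C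
A4 | alternative 2 | 3-benzoyloxy-2,4-bis(benzyloxy)-5-methoxycyclohexanone configured as in the target | CO[C@@H]1CC(=O)[C@@H](OCc2ccccc2)[C@@H](OC(=O)c2ccccc2)[C@@H]1OCc1ccccc1
A5 | alternative 2 | methyl 3-O-benzoyl-2,4-di-O-benzyl-6-deoxy-β-D-arabino-hex-5-enopyranoside (from an altropyranoside) | CO[C@@H]1OC(=C)[C@@H](OCc2ccccc2)[C@@H](OC(=O)c2ccccc2)[C@@H]1OCc1ccccc1
A6 | alternative 3 | cyclohexene with C1 methyl ether, free C6 hydroxyl, C5 benzoate, tert-butyldimethylsilyl ether on C4 and tert-butyldiphenylsilyl ether on C7 | CO[C@@H]1C=C(CO[Si](c2ccccc2)(c2ccccc2)C(C)(C)C)[C@@H](O[Si](C)(C)C(C)(C)C)[C@@H](OC(=O)c2ccccc2)[C@@H]1O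
A7 | alternative 3 | (Z)-2-benzoyloxy-3-(tert-butyldimethylsilyloxy)-4-[(tert-butyldiphenylsilyloxy)methyl]-6,6-dimethoxyhex-4-enal configured as in the target | COC(OC)/C=C(CO[Si](c1ccccc1)(c1ccccc1)C(C)(C)C)\[C@@H](O[Si](C)(C)C(C)(C)C)[C@@H](OC(=O)c1ccccc1)C=O
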